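**Plan**
- Retrosynthesis: the 2,5-dihydroxy-1,4-benzoquinone is first traced back to its hydroquinone tetramethyl ether (arene level). The benzylic C1'–C2' bond is cut next (chain numbered C1'–C15' from the ring), and last the two aryl–CH3 bonds, back to 1,2,4,5-tetramethoxybenzene.
- Enabling feature: ring carbons C3 and C6 each carry one sp3 carbon (the C3-methyl carbon and chain carbon C1'), and the twofold symmetry of the 2,5-dioxygenated quinone ring exchanges them. The target is therefore a symmetric 3,6-dimethyl compound homologated once at one methyl group.
- Polarity: at the quinone level C1' is an acceptor (o-quinone methide carbon), like C2' of an alkyl bromide. At the arene level the ring is hexasubstituted and the two homotopic methyl groups are the only metalatable C–H, so C1' becomes a donor.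
- Forward: the ring is bought; the two methyl groups come from two directed ortho-lithiations; the C14 chain is joined by a desymmetrising lateral metalation–alkylation; CAN oxidation and hydrolysis then reveal the dihydroxyquinone.
- Stereochemistry: the only element is the Z-C10'=C11' alkene. It is bought in (Z)-tetradec-9-en-1-ol and carried through steps that use no hydrogenation, no radical chain and no strong acid.

Key step: step 4

Remark: 1,2,4,5-tetramethoxybenzene and (Z)-tetradec-9-en-1-ol (myristoleyl alcohol) are assumed to be purchasable.

**Step 1**
Reactants: 1 1,2,4,5-tetramethoxybenzene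
Product: 3 1,2,4,5-tetramethoxy-3-methylbenzene, via aryllithium 2 (not isolated)
Conditions: n-BuLi (1.1 equiv), THF, 0 °C to rt; then MeI, 0 °C to rt
Reagents that add atoms: iodomethane, CI
Why: Directed ortho-metalation should lithiate a ring C–H flanked by two methoxy groups, and the aryllithium is then methylated by SN2 attack on MeI.

**Step 2**
Reactants: 3 1,2,4,5-tetramethoxy-3-methylbenzene
Product: 5 1,2,4,5-tetramethoxy-3,6-dimethylbenzene, via aryllithium 4 (not isolated)
Conditions: n-BuLi (1.2 equiv), TMEDA, THF, 0 °C to rt; then MeI, 0 °C to rt
Reagents that add atoms: iodomethane, CI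
Why: A second directed ortho-metalation should take the last ring C–H, again flanked by two methoxy groups and kinetically preferred over the benzylic C–H with a plain alkyllithium, and methylation gives the symmetric arene.

**Step 3**
Reactants: 6 (Z)-tetradec-9-en-1-ol
Product: 7 (Z)-14-bromotetradec-5-ene [(Z)-tetradec-9-en-1-yl bromide]
Conditions: CBr4, PPh3, CH2Cl2, 0 °C
Reagents that add atoms: carbon tetrabromide, BrC(Br)(Br)Br
Why: The Appel reaction should convert the primary alcohol into the bromide by SN2 displacement of the oxyphosphonium group under neutral conditions that leave the Z-alkene untouched.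

**Step 4**
Reactants: 5 1,2,4,5-tetramethoxy-3,6-dimethylbenzene; 7 (Z)-14-bromotetradec-5-ene
Product: 9 1,2,4,5-tetramethoxy-3-methyl-6-[(Z)-pentadec-10-en-1-yl]benzene, via benzylpotassium 8 (not isolated)
Conditions: 5 (1.5 equiv), n-BuLi/KOt-Bu (1.2 equiv each), THF, −78 to −50 °C; then 7 (1.0 equiv), −78 to 0 °C; H2O
Reagents that add atoms: none
Why: The n-BuLi/KOt-Bu superbase should remove a proton from one of the two homotopic methyl groups of 5 (lateral metalation) to give benzylpotassium 8, held by the two flanking methoxy oxygens, and 8 then displaces bromide from the primary bromide 7 in an SN2 reaction that forms the C1'–C2' bond. The closest known reaction type is the Schlosser-base benzylic metalation–alkylation of methylanisoles. No ring is closed and no stereocentre is formed, and the Z-alkene of 7 is a spectator because 5 is in excess over the base, so no free superbase remains to deprotonate an allylic position when 7 is added. The selectivity needed is benzylic over ring or O-methyl metalation and mono- over dialkylation: the first is secured by the hexasubstituted ring of 5, which has no ring C–H, and the second by the charge of 8, which disfavours a second deprotonation, together with the excess of 5. The step is a polarity reversal, since C1' is an acceptor carbon at the quinone level and becomes a donor only at the arene level chosen here. Unreacted 5 should be easy to recover because 9 is far less polar.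

**Step 5**
Reactants: 9 1,2,4,5-tetramethoxy-3-methyl-6-[(Z)-pentadec-10-en-1-yl]benzene
Product: 10 2,5-dimethoxy-3-methyl-6-[(Z)-pentadec-10-en-1-yl]cyclohexa-2,5-diene-1,4-dione
Conditions: CAN (2.5 equiv), MeCN/THF/H2O, 0 °C
Reagents that add atoms: water, O
Why: CAN oxidative demethylation (two one-electron oxidations, water attacking a para pair of methoxy-bearing carbons with loss of methanol) is the standard route from 1,2,4,5-tetramethoxyarenes to 2,5-dimethoxy-1,4-benzoquinones, and the electron-rich arene should be oxidised far faster than the isolated Z-alkene.

**Step 6**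
Reactants: 10 2,5-dimethoxy-3-methyl-6-[(Z)-pentadec-10-en-1-yl]cyclohexa-2,5-diene-1,4-dione
Product: 11 2,5-dihydroxy-3-methyl-6-[(Z)-pentadec-10-en-1-yl]cyclohexa-2,5-diene-1,4-dione
Conditions: 2 M aq NaOH, EtOH, 60 °C, Ar; then 1 M HCl to pH 1–2
Reagents that add atoms: sodium hydroxide, [Na+].[OH-]
Why: Both methoxy groups are vinylogous methyl esters and should be exchanged by hydroxide through conjugate addition–elimination (vinylogous saponification), the product resting as its stable dianion until acidification, while the isolated Z-alkene is inert to aqueous base.

**Compound list**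
1 | 1,2,4,5-tetramethoxybenzene | COc1cc(OC)c(OC)cc1OC | starting material
2 | (2,3,5,6-tetramethoxyphenyl)lithium | [Li]c1c(OC)c(OC)cc(OC)c1OC | intermediate
3 | 1,2,4,5-tetramethoxy-3-methylbenzene | Cc1c(OC)c(OC)cc(OC)c1OC | intermediate
4 | (2,3,5,6-tetramethoxy-4-methylphenyl)lithium | [Li]c1c(OC)c(OC)c(C)c(OC)c1OC | intermediate
5 | 1,2,4,5-tetramethoxy-3,6-dimethylbenzene | Cc1c(OC)c(OC)c(C)c(OC)c1OC | intermediate
6 | (Z)-tetradec-9-en-1-ol | CCCC/C=C\CCCCCCCCO | starting material
7 | (Z)-14-bromotetradec-5-ene | CCCC/C=C\CCCCCCCCBr | intermediate
8 | (2,3,5,6-tetramethoxy-4-methylbenzyl)potassium | [K+].[CH2-]c1c(OC)c(OC)c(C)c(OC)c1OC | intermediate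
9 | 1,2,4,5-tetramethoxy-3-methyl-6-[(Z)-pentadec-10-en-1-yl]benzene | CCCC/C=C\CCCCCCCCCc1c(OC)c(OC)c(C)c(OC)c1OC | intermediate
10 | 2,5-dimethoxy-3-methyl-6-[(Z)-pentadec-10-en-1-yl]cyclohexa-2,5-diene-1,4-dione | CCCC/C=C\CCCCCCCCCC1=C(OC)C(=O)C(C)=C(OC)C1=O | intermediate
11 | 2,5-dihydroxy-3-methyl-6-[(Z)-pentadec-10-en-1-yl]cyclohexa-2,5-diene-1,4-dione | CCCC/C=C\CCCCCCCCCC1=C(O)C(=O)C(C)=C(O)C1=O | target

**Step count**
Total steps: 6. Longest linear sequence: 5 (steps 1, 2, 4, 5, 6 from compound 1); the bromide branch adds step 3.

**Steps most likely to fail**

Step 4. The lateral metalation may be incomplete or may be diverted to attack at an O-methyl group. The benzylpotassium may also act as a base and eliminate HBr from the bromide, or a second metalation may lead to double alkylation. The fallback reverses the polarity of the coupling so that C1' is the electrophile. It sets out from 3 and 7 and comes back at 9. Blanc chloromethylation of 3 (paraformaldehyde, conc. HCl, AcOH, 40 °C) at its only free ring position should give 3-(chloromethyl)-1,2,4,5-tetramethoxy-6-methylbenzene F1. Bromide 7 with Mg in THF should give (Z)-tetradec-9-en-1-ylmagnesium bromide F2. A copper-catalysed sp3–sp3 Grignard coupling of F1 with F2 (Li2CuCl4 cat., THF, −20 to 0 °C) should then give 9, and step 2 is no longer needed.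

Step 5. The radical cation may lose a benzylic proton and lead to side-chain oxidation. Demethylation may occur at an ortho pair of methoxy groups instead of a para pair, or the long exposure needed for a poorly soluble substrate may start to attack the alkene. The fallback separates oxidation from unmasking. It sets out from 9 and comes back at 10. Constant-current anodic oxidation of 9 in 1% KOH/MeOH (Pt anode, 0 °C) should add methoxide at a para pair of methoxy-bearing carbons and give the quinone bis(dimethyl ketal) 1,3,3,4,6,6-hexamethoxy-2-methyl-5-[(Z)-pentadec-10-en-1-yl]cyclohexa-1,4-diene F3. Mild hydrolysis of F3 (aq AcOH, rt) should release 10.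

Step 6. The hydrolysis may stall after the first methoxy group, or the electron-rich dianion may degrade by aerial oxidation in hot base. The fallback changes the bond that is broken, from the ring C–O bond (addition–elimination) to the O–CH3 bond (SN2 at methyl) under non-hydrolytic conditions. It sets out from 10 and comes back at 11. Heating 10 with excess LiCl in DMF at 90–100 °C should demethylate both vinylogous esters to the dilithium salt, and dilute HCl should then give 11. This fallback makes no new compound (F0).

**Further compounds**
F1 | step 4 | 3-(chloromethyl)-1,2,4,5-tetramethoxy-6-methylbenzene | ClCc1c(OC)c(OC)c(C)c(OC)c1OC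
F2 | step 4 | (Z)-tetradec-9-en-1-ylmagnesium bromide | CCCC/C=C\CCCCCCCC[Mg]Br
F3 | step 5 | 1,3,3,4,6,6-hexamethoxy-2-methyl-5-[(Z)-pentadec-10-en-1-yl]cyclohexa-1,4-diene | CCCC/C=C\CCCCCCCCCC1=C(OC)C(OC)(OC)C(C)=C(OC)C1(OC)OC
F0 | step 6 | none | none
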